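Intermediate, target and over-reaction product cannot together exceed what the coupling has passed on, so I count that first.

| setting | south-east | north | Monday's | Tuesday's |
|---|---|---|---|---|
| starting material | 0.010 M | 0.010 M | 0.010 M | 0.010 M |
| coupling partner | 0.65 equiv | 2.6 equiv | 1.30 equiv | 1.30 equiv |
| temperature | 65 °C | 82 °C | 70 °C | 95 °C |
| remark | run made earlier | run made earlier |  |  |
| time |  |  | 2.0 h | 2.0 h |

| run | time / min | target / % | intermediate / % | starting material / % | over-reaction product / % |
|---|---|---|---|---|---|
| south-east | 6.00 | 0 | 0.9 | 97.8 | 0.6 |
| south-east | 12.0 | 0.1 | 2.5 | 97.4 | 0.5 |
| south-east | 30.0 | 0.5 | 5.5 | 91.3 | 1.3 |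
| south-east | 80.0 | 1.1 | 13.2 | 82.1 | 0 |
| north | 3.00 | 0.4 | 7.0 | 92.3 | 0.1 |
| north | 6.00 | 0.5 | 14.2 | 84.7 | 0 |
| north | 15.0 | 2.0 | 28.0 | 67.7 | 0.5 |
| north | 40.0 | 11.2 | 44.3 | 37.2 | 3.6 |

(each reading ± 0.5 percentage points)

- in percentages every species weighs as the starting material in it: one homo dimer counts as two
- the analysis behind the earlier runs scatters by 0.5 percentage points, standard deviation
- candidate steps: starting material + coupling partner -> intermediate; intermediate -> target; 2 starting material -> homo dimer; target -> over-reaction product

1. which of these there is most of at the end, counted by the starting material in it, Monday's (starting material / target / intermediate / over-reaction product)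
2. which of these there is most of at the end, counted by the starting material in it, Tuesday's (starting material / target / intermediate / over-reaction product)
3. the largest of these amounts at the end, in percent of the starting material charged, Monday's
4. the largest of these amounts at the end, in percent of the starting material charged, Tuesday's

At its last reading the south-east run has coupled 14.3% and the north run 59.1%, each the sum of intermediate, target and over-reaction product. Inverting the second-order rate law for unequal charges gives rate constant times starting concentration: 0.00336 min⁻¹ in south-east, 0.00994 min⁻¹ in north. Interpolating its logarithm in temperature and multiplying by the time gives 0.555 for Monday's flask. I call this the coupling number: rate constant times starting concentration times time, a second-order Damköhler number.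

The balance shortfalls, 3.60% and 3.70%, I read as homo dimer. Shortfall over coupled amount, times equivalents, gives 0.164 and 0.163, so I carry 0.163 as a small correction.

For Monday's flask the rate law gives 44.0% coupled, and the correction leaves 50.5% starting material. That is more than the coupled sum, so starting material leads however that sum divides. Tuesday's number, extrapolated beyond the runs, is 2.73, giving 84.6% coupled and 4.75% starting material. Far more is coupled than left, so the leader lies among the coupled species, and here one number is not enough: it cannot divide them.

The forecast gives starting material at 51% (46% to 56%) for Monday's flask and over-reaction product at 62% (50% to 72%) for Tuesday's, its step from target to over-reaction product “with its temperature dependence poorly known”.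

Monday's flask ends with starting material leading at 50.9%, Tuesday's with over-reaction product at 71.8%, 9.8 percentage points above the forecast.

    starting material + coupling partner → intermediate (k = 28.0 M⁻¹ h⁻¹, Ea = 67.0 kJ mol⁻¹)
    intermediate → target (k = 0.175 h⁻¹, Ea = 122 kJ mol⁻¹)
    2 starting material → homo dimer (k = 3.12 M⁻¹ h⁻¹, Ea = 57.0 kJ mol⁻¹)
    target → over-reaction product (k = 0.253 h⁻¹, Ea = 114 kJ mol⁻¹)
    (constants at 70 °C)

The neighbouring flask is Monday's read at 50 min, so its coupling number is Monday's scaled by time, 0.231. The rate law gives 23.7% coupled, and the correction leaves 73.3% starting material. That flask holds 72.8% starting material.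

(All runs come from a simulation with constants of no real substance; scatter was added.)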